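(The constants stand for no real mixture; the flask was simulated.)

At early times in this flask, each target that appears meets a solution still rich in starting material, the limiting reagent at one equivalent against 1.10 equiv of reagent in the second phase.

starting material 0.012 M; reagent in the second phase 1.10 equiv; time 1.0 h; volume of the second phase over the first 0.50

    reagent in the reaction phase ⇌ reagent in the second phase, rate k1*([reagent in the reaction phase] - [reagent in the second phase]/K1) per volume of the first phase (K1 = 0.55, k1 = 8.2 × 10⁻⁴ /s)
    starting material + reagent in the reaction phase → target (k2 = 2.3 /M/s)
    target ⇌ product in the second phase, rate k3*([target] - [product in the second phase]/K3) per volume of the first phase (K3 = 2.6, k3 = 7.8 × 10⁻⁴ /s)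
    target → decomposed product (k4 = 9.2 × 10⁻⁴ /s)
    starting material + target → side product (k5 = 0.27 /M/s)
    crystals ⇌ target, rate k6*(cs6 - [target]) while solid is left; crystals form when [target] > cs6 (cs6 = 0.20 mM, k6 = 0.0068 /s)
    target → over-reaction product (k7 = 2.8 × 10⁻⁷ /s)

- percentages count the starting material that a species holds: one side product counts as two
- target is meant together with its product in the second phase and crystals
- in the second phase: reagent in the second phase, product in the second phase; everything else is in the first
- charges count per volume of the first phase; a concentration in a rate is the amount of a species over the volume of its own phase; every rate counts per litre of the first phase
- solid, in amounts per volume of the solution: crystals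
- run time (flask): 1.0 h

- amount of target and product in the second phase and crystals together at 1.0 h, in percent of the starting material charged
- concentration of target in solution at 1.0 h, in percent of saturation

Two views stand at the board, both in fractions of the charge. The first says crystals hold dissolved target at saturation, 1.67% of the charge. Reagent in the second phase crosses with a rate constant of 0.00298 /s, so at the start the feed is 0.00328 /s of the charge per second. Against that feed, side product forms in 1.65% of couplings, and decomposition at saturation takes 5.52% in the run. This view therefore expects y near 91.2%.

I hold the other view. For crystals to swallow that starting feed, the excess over saturation would have to reach 48.2% of the charge, far more than saturation itself. So I treat dissolved target as a passing stream and count a race. My quantity is the interception number φ = 0.381, the rate at which starting material as charged catches a dissolved target over the rate at which that target leaves by crystals, decomposition and transfer.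

Now the balance of starting material: a coupling spends one, and a catch spends one more and destroys the target, so one side product counts as two. The feed cancels. Running the fraction left from the full charge down to none gives the side-product loss L = 1 − ln(1 + 2φ)/(2φ), here 25.7%. That leaves 74.3% for target and decomposed product together, and my reckoning stops there.

The forecast gives 63% and 92%, holding that “This supersaturation drives the side reaction”. The simulation gives 63.8% and 92.6%, so the forecast stands, with side product at 22.7% against my 25.7%.

At 0.100 h, with coupling and catching running side by side, starting material stood at 32.3% and side product at 17.4%; by 0.500 h starting material was down to 0.0731% and side product had reached 22.7%. From then to 1.0 h, crystals went from 60.0% to 59.3% and decomposed product from 10.9% to 13.5%, and this late stretch, ending with dissolved target at 92.6% of saturation, is where the saturation view comes close.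

In the neighbour flask, charged with 0.020 M, the interception number rises to 0.635, and the same balance gives a loss of 35.5%. That neighbour gives 30.6% of side product, 10.8% of decomposed product and y of 58.6%.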